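**Retrosynthetic overview**
- The target is released by one global hydrogenolysis of three benzyl groups; its aryl ketone comes from oxidation of a benzylic carbinol.
- The ring A–C1 bond is made by adding an arylmagnesium reagent to an α-aryloxy aldehyde, which comes from ozonolysis of a terminal vinyl group.
- Key step: the C2–O(aryl) bond and the only stereocentre are made together by a Pd-catalysed dynamic kinetic asymmetric allylic etherification of racemic butadiene monoepoxide with benzyl syringate. This replaces the usual α-bromoketone/phenol SN2 plus formaldehyde aldol.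
- No ring is formed: ring A is bought as 4-bromo-2,6-dimethoxyphenol and ring B as syringic acid.

Assumption: the (S,S)-DACH-naphthyl Trost ligand is taken to give the (R)-configured allyl aryl ether in step 2; the sense is confirmed on the first batch (Mosher ester), and the (R,R)-ligand is used if it proves opposite.

**Step 1**
Reactants: 1 syringic acid (4-hydroxy-3,5-dimethoxybenzoic acid)
Product: 2 benzyl 4-hydroxy-3,5-dimethoxybenzoate
Conditions: BnBr (1.05 equiv), KHCO3 (1.1 equiv), DMF, 40 °C
Reagents that add atoms: benzyl bromide, BrCc1ccccc1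
Why: Bicarbonate ionises only the carboxylic acid, so SN2 O-alkylation gives the benzyl ester and leaves the hindered phenol free (chemoselective carboxylate alkylation).

**Step 2**
Reactants: 2 benzyl 4-hydroxy-3,5-dimethoxybenzoate; 3 racemic 2-vinyloxirane (butadiene monoepoxide, 1.2 equiv)
Product: 4 benzyl 4-{[(2R)-1-hydroxybut-3-en-2-yl]oxy}-3,5-dimethoxybenzoate
Conditions: Pd2(dba)3·CHCl3 (1 mol%), (S,S)-DACH-naphthyl Trost ligand (3 mol%), CH2Cl2, 0 °C to rt, stopped at full conversion of 2
Reagents that add atoms: none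
Why: Proposed new method: zerovalent palladium opens both enantiomers of 3 to 1-(hydroxymethyl)allyl complexes that interconvert by η3–η1–η3 isomerisation faster than they are trapped, the phenol (pKa about 9) protonates the alkoxide, and the hydrogen-bonded phenoxide attacks the internal allyl terminus inside the chiral ligand pocket, setting C2 as R; the closest known reaction type is the Trost dynamic kinetic asymmetric allylic alkylation of butadiene monoepoxide with imide and alcohol pronucleophiles, together with Pd-catalysed asymmetric O-allylation of 2,6-disubstituted phenols.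

**Step 3**
Reactants: 4 benzyl 4-{[(2R)-1-hydroxybut-3-en-2-yl]oxy}-3,5-dimethoxybenzoate
Product: 5 benzyl 4-{[(2R)-1-(benzyloxy)but-3-en-2-yl]oxy}-3,5-dimethoxybenzoate
Conditions: BnOC(=NH)CCl3 (1.5 equiv), TfOH (5 mol%), CH2Cl2/cyclohexane, 0 °C
Reagents that add atoms: benzyl 2,2,2-trichloroacetimidate, N=C(OCc1ccccc1)C(Cl)(Cl)Cl
Why: Acid-catalysed trichloroacetimidate benzylation protects the primary alcohol without base, so the benzyl ester is not transesterified and the stereocentre is untouched.

**Step 4**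
Reactants: 5 benzyl 4-{[(2R)-1-(benzyloxy)but-3-en-2-yl]oxy}-3,5-dimethoxybenzoate
Product: 7 benzyl 4-{[(2S)-1-(benzyloxy)-3-oxopropan-2-yl]oxy}-3,5-dimethoxybenzoate, via secondary ozonide 6 (not isolated)
Conditions: O3, CH2Cl2, −78 °C (Sudan red 7B end point); then PPh3, −78 °C to rt; quick silica plug, used the same day
Reagents that add atoms: ozone, [O-][O+]=O
Why: Criegee ozonolysis cleaves the terminal alkene much faster than it attacks the arene or benzyl ethers, and neutral reductive work-up gives the aldehyde without epimerisation (the descriptor changes from R to S only because CHO outranks CH2OBn).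

**Step 5**
Reactants: 8 4-bromo-2,6-dimethoxyphenol
Product: 9 2-(benzyloxy)-5-bromo-1,3-dimethoxybenzene
Conditions: BnBr (1.1 equiv), K2CO3 (1.0 equiv), DMF, rt
Reagents that add atoms: benzyl bromide, BrCc1ccccc1
Why: Williamson etherification of the phenoxide protects the ring A phenol as a benzyl ether that survives Grignard formation.

**Step 6**
Reactants: 9 2-(benzyloxy)-5-bromo-1,3-dimethoxybenzene (1.4 equiv); 7 benzyl 4-{[(2S)-1-(benzyloxy)-3-oxopropan-2-yl]oxy}-3,5-dimethoxybenzoate
Product: 11 benzyl 4-({(2S)-3-(benzyloxy)-1-[4-(benzyloxy)-3,5-dimethoxyphenyl]-1-hydroxypropan-2-yl}oxy)-3,5-dimethoxybenzoate (both C1 epimers), via arylmagnesium bromide 10 (not isolated)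
Conditions: Mg turnings, THF, 45 °C; then 7, THF, −78 °C; aq. NH4Cl
Reagents that add atoms: none
Why: Grignard 1,2-addition to the aldehyde at −78 °C is far faster than attack on the electron-rich benzyl benzoate or α-deprotonation, so C2 keeps its configuration, and the new carbinol centre is irrelevant because it is oxidised in step 7.

**Step 7**
Reactants: 11 benzyl 4-({(2S)-3-(benzyloxy)-1-[4-(benzyloxy)-3,5-dimethoxyphenyl]-1-hydroxypropan-2-yl}oxy)-3,5-dimethoxybenzoate
Product: 12 benzyl 4-({(2S)-3-(benzyloxy)-1-[4-(benzyloxy)-3,5-dimethoxyphenyl]-1-oxopropan-2-yl}oxy)-3,5-dimethoxybenzoate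
Conditions: Dess–Martin periodinane (1.3 equiv), CH2Cl2, 0 °C to rt
Reagents that add atoms: none
Why: Dess–Martin oxidation converts both carbinol epimers into the single aryl ketone under near-neutral conditions that do not enolise the adjacent aryloxy-bearing stereocentre.

**Step 8**
Reactants: 12 benzyl 4-({(2S)-3-(benzyloxy)-1-[4-(benzyloxy)-3,5-dimethoxyphenyl]-1-oxopropan-2-yl}oxy)-3,5-dimethoxybenzoate
Product: 13 4-{[(2S)-3-hydroxy-1-(4-hydroxy-3,5-dimethoxyphenyl)-1-oxopropan-2-yl]oxy}-3,5-dimethoxybenzoic acid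
Conditions: H2 (1 atm), Pd(OH)2/C, EtOAc/EtOH 1:1, rt, stopped as soon as debenzylation is complete
Reagents that add atoms: none
Why: Catalytic hydrogenolysis removes the aryl benzyl ether, the benzyl ester and the primary benzyl ether in one neutral operation, avoiding the base that would cause epimerisation, retro-aldol or β-elimination of the β-hydroxy ketone.

**Compound list**
1 | syringic acid (4-hydroxy-3,5-dimethoxybenzoic acid) | COc1cc(C(=O)O)cc(OC)c1O | starting material
2 | benzyl 4-hydroxy-3,5-dimethoxybenzoate | COc1cc(C(=O)OCc2ccccc2)cc(OC)c1O | intermediate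
3 | racemic 2-vinyloxirane (butadiene monoepoxide) | C=CC1CO1 | starting material
4 | benzyl 4-{[(2R)-1-hydroxybut-3-en-2-yl]oxy}-3,5-dimethoxybenzoate | C=C[C@H](CO)Oc1c(OC)cc(C(=O)OCc2ccccc2)cc1OC | intermediate
5 | benzyl 4-{[(2R)-1-(benzyloxy)but-3-en-2-yl]oxy}-3,5-dimethoxybenzoate | C=C[C@H](COCc1ccccc1)Oc1c(OC)cc(C(=O)OCc2ccccc2)cc1OC | intermediate
6 | benzyl 4-{[(1S)-2-(benzyloxy)-1-(1,2,4-trioxolan-3-yl)ethyl]oxy}-3,5-dimethoxybenzoate (secondary ozonide of 5, both epimers at the trioxolane carbon; not isolated) | O1COC(O1)[C@H](COCc1ccccc1)Oc1c(OC)cc(C(=O)OCc2ccccc2)cc1OC | intermediate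
7 | benzyl 4-{[(2S)-1-(benzyloxy)-3-oxopropan-2-yl]oxy}-3,5-dimethoxybenzoate | O=C[C@H](COCc1ccccc1)Oc1c(OC)cc(C(=O)OCc2ccccc2)cc1OC | intermediate
8 | 4-bromo-2,6-dimethoxyphenol | COc1cc(Br)cc(OC)c1O | starting material
9 | 2-(benzyloxy)-5-bromo-1,3-dimethoxybenzene | COc1cc(Br)cc(OC)c1OCc1ccccc1 | intermediate
10 | [4-(benzyloxy)-3,5-dimethoxyphenyl]magnesium bromide (not isolated) | COc1cc([Mg]Br)cc(OC)c1OCc1ccccc1 | intermediate
11 | benzyl 4-({(2S)-3-(benzyloxy)-1-[4-(benzyloxy)-3,5-dimethoxyphenyl]-1-hydroxypropan-2-yl}oxy)-3,5-dimethoxybenzoate (both C1 epimers) | COc1cc(C(O)[C@H](COCc2ccccc2)Oc2c(OC)cc(C(=O)OCc3ccccc3)cc2OC)cc(OC)c1OCc1ccccc1 | intermediate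
12 | benzyl 4-({(2S)-3-(benzyloxy)-1-[4-(benzyloxy)-3,5-dimethoxyphenyl]-1-oxopropan-2-yl}oxy)-3,5-dimethoxybenzoate | COc1cc(C(=O)[C@H](COCc2ccccc2)Oc2c(OC)cc(C(=O)OCc3ccccc3)cc2OC)cc(OC)c1OCc1ccccc1 | intermediate
13 | 4-{[(2S)-3-hydroxy-1-(4-hydroxy-3,5-dimethoxyphenyl)-1-oxopropan-2-yl]oxy}-3,5-dimethoxybenzoic acid | COc1cc(C(=O)[C@H](CO)Oc2c(OC)cc(C(=O)O)cc2OC)cc(OC)c1O | target

**Totals**
Total step count: 8. Longest linear sequence: 7 steps (steps 1, 2, 3, 4, 6, 7, 8); step 5 is the side branch that makes the ring A fragment.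

**Three steps most likely to fail, with fallbacks**

1. Step 2 (key etherification). The hindered, fairly acidic phenol may give the linear 1,4-ether. The allyl aryl ether can also re-ionise on palladium, which would erode regio- and enantiopurity. Fallback, setting out from 2 and coming back at 5 (step 3 is then not needed): the allyl partner is changed to the linear carbonate methyl (2E)-4-(benzyloxy)but-2-en-1-yl carbonate F1, made from commercial (E)-4-(benzyloxy)but-2-en-1-ol with methyl chloroformate and pyridine. Phenol 2, deprotonated in the flask with LiOt-Bu, is coupled with it in THF using [Ir(cod)Cl]2 and a binaphthol-derived bis(1-phenylethyl)amine phosphoramidite. This branched-selective allylic etherification proceeds through an enantioface-selectively formed allyliridium complex, is not reversible under the conditions, and delivers 5 directly; the ligand enantiomer is chosen to give R.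

2. Step 6 (with the handling of aldehyde 7). The α-aryloxy aldehyde can epimerise or lose benzyl alcohol under the basic Grignard conditions, and the benzyl ester can be attacked. Fallback, setting out from 7 and 10 and coming back at 12 (step 7 is then not needed): Pinnick oxidation of 7 (NaClO2, NaH2PO4, 2-methyl-2-butene, t-BuOH/H2O) gives (2S)-3-(benzyloxy)-2-{4-[(benzyloxy)carbonyl]-2,6-dimethoxyphenoxy}propanoic acid F2. This is converted with EtSH, DCC and catalytic DMAP at −20 °C into the S-ethyl thioester F3. Grignard reagent 10 is quenched with B(OMe)3 and aqueous HCl to give [4-(benzyloxy)-3,5-dimethoxyphenyl]boronic acid F4. A base-free Liebeskind–Srogl coupling of F3 with F4 (Pd2(dba)3, tri(2-furyl)phosphine, the monovalent copper carboxylate CuO2CC4H3S, THF, 50 °C) forms ketone 12 directly, without any carbanion or alkoxide near the stereocentre.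

3. Step 8 (global hydrogenolysis). The primary benzyl ether cleaves more slowly than the other two benzyl groups, and prolonged exposure risks reduction of the aryl ketone or hydrogenolysis of the α-aryloxy C–O bond. Fallback, setting out from 4 and coming back at 13: the primary alcohol is carried as a silyl ether instead.
   - TBSCl and imidazole in DMF give the tert-butyldimethylsilyl ether F5.
   - Ozonolysis as in step 4 passes through the secondary ozonide F6 and gives the silyloxy aldehyde F7.
   - Addition of Grignard reagent 10 gives the carbinol F8, and Dess–Martin oxidation gives the silyloxy ketone F9.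
   - HF·pyridine in THF at 0 °C frees the primary alcohol to give the dibenzyl hydroxy ketone F10.
   - A short hydrogenolysis (H2, Pd/C, EtOAc, under one hour) then has to remove only the two easily cleaved benzyl groups and gives 13.

**Further compounds**
F1 | step 2 | methyl (2E)-4-(benzyloxy)but-2-en-1-yl carbonate | COC(=O)OC/C=C/COCc1ccccc1
F2 | step 6 | (2S)-3-(benzyloxy)-2-{4-[(benzyloxy)carbonyl]-2,6-dimethoxyphenoxy}propanoic acid | OC(=O)[C@H](COCc1ccccc1)Oc1c(OC)cc(C(=O)OCc2ccccc2)cc1OC
F3 | step 6 | S-ethyl (2S)-3-(benzyloxy)-2-{4-[(benzyloxy)carbonyl]-2,6-dimethoxyphenoxy}propanethioate | CCSC(=O)[C@H](COCc1ccccc1)Oc1c(OC)cc(C(=O)OCc2ccccc2)cc1OC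
F4 | step 6 | [4-(benzyloxy)-3,5-dimethoxyphenyl]boronic acid | COc1cc(B(O)O)cc(OC)c1OCc1ccccc1
F5 | step 8 | benzyl 4-{[(2R)-1-{[tert-butyl(dimethyl)silyl]oxy}but-3-en-2-yl]oxy}-3,5-dimethoxybenzoate | C=C[C@H](CO[Si](C)(C)C(C)(C)C)Oc1c(OC)cc(C(=O)OCc2ccccc2)cc1OC
F6 | step 8 | benzyl 4-{[(1S)-2-{[tert-butyl(dimethyl)silyl]oxy}-1-(1,2,4-trioxolan-3-yl)ethyl]oxy}-3,5-dimethoxybenzoate | O1COC(O1)[C@H](CO[Si](C)(C)C(C)(C)C)Oc1c(OC)cc(C(=O)OCc2ccccc2)cc1OC
F7 | step 8 | benzyl 4-{[(2S)-1-{[tert-butyl(dimethyl)silyl]oxy}-3-oxopropan-2-yl]oxy}-3,5-dimethoxybenzoate | O=C[C@H](CO[Si](C)(C)C(C)(C)C)Oc1c(OC)cc(C(=O)OCc2ccccc2)cc1OC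
F8 | step 8 | benzyl 4-({(2S)-1-[4-(benzyloxy)-3,5-dimethoxyphenyl]-3-{[tert-butyl(dimethyl)silyl]oxy}-1-hydroxypropan-2-yl}oxy)-3,5-dimethoxybenzoate | COc1cc(C(O)[C@H](CO[Si](C)(C)C(C)(C)C)Oc2c(OC)cc(C(=O)OCc3ccccc3)cc2OC)cc(OC)c1OCc1ccccc1
F9 | step 8 | benzyl 4-({(2S)-1-[4-(benzyloxy)-3,5-dimethoxyphenyl]-3-{[tert-butyl(dimethyl)silyl]oxy}-1-oxopropan-2-yl}oxy)-3,5-dimethoxybenzoate | COc1cc(C(=O)[C@H](CO[Si](C)(C)C(C)(C)C)Oc2c(OC)cc(C(=O)OCc3ccccc3)cc2OC)cc(OC)c1OCc1ccccc1
F10 | step 8 | benzyl 4-({(2S)-1-[4-(benzyloxy)-3,5-dimethoxyphenyl]-3-hydroxy-1-oxopropan-2-yl}oxy)-3,5-dimethoxybenzoate | COc1cc(C(=O)[C@H](CO)Oc2c(OC)cc(C(=O)OCc3ccccc3)cc2OC)cc(OC)c1OCc1ccccc1
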